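**Retrosynthetic overview**

1. The triene side chain is cut between the methylene-bearing carbon and the diene: Stille union of a cyclopentane enol triflate with a (2Z,4E)-dienylstannane; acetylation, desilylation and MnO2 oxidation of the allylic alcohol finish the route.
2. Cyclopentane (second ring): Dieckmann closure onto the finished cyclohexane; its CH–OH comes from a hydroxyl-directed ketone reduction, the C(OH)CH3 from methyl addition to the cyclohexanone, the spiro centre from C-alkylation of a cyclic β-keto ester.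
3. Cyclohexane (first ring, key step): a domino Knoevenagel condensation / anti iodo-carbocyclization closes the bond between the ring CH that carries the hydroxypropyl chain and the ring carbon that carries the exocyclic alkylidene, from a linear alkynyl β-keto ester and 4-silyloxybutanal; iodine is later exchanged for methyl.
4. Enabling feature: the tertiary C–OH of the cyclohexane and the CH–OH of the cyclopentane sit 1,3 across the spiro carbon, so the spiro carbon is the α-carbon of a latent β-keto ester and the cyclohexane CH bearing the hydroxypropyl chain is its β-carbon (an electrophilic alkylidene carbon after condensation); the exocyclic tetrasubstituted enal is a latent alkyne.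
5. Absolute configuration comes from a removable 8-phenylmenthyl ester; the other four stereocentres are relayed from the first one.

Key step: step 4

Remarks on the chemistry
- Numbering used below (iridal type): C-1 aldehyde carbon, C-2 its α-carbon (methyl C-25), C-3 to C-5 hydroxypropyl chain (C-3 = CH2OH), C-6 to C-11 cyclohexane (C-6 = CH with the chain, C-7 = alkylidene carbon, C-10 = C(OH)CH3, C-11 = spiro carbon), C-12, C-13, C-14, C-26 rest of the cyclopentane (C-26 = CHOH, C-14 bears the triene), C-15 to C-19 triene, C-28 the CH2OAc carbon.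
- The enantiomer of 8-phenylmenthol used is the one that shields the alkylidene face whose blocking leads to the target configuration at C-6.
- Keto–enol mixtures and the E/Z mixture of the Knoevenagel adduct are written without the labile stereo-element.

Step 1
Reactants: 1 8-phenylmenthol of the handedness that delivers the target configuration at C-6 in step 4; 2 2,2,6-trimethyl-4H-1,3-dioxin-4-one
Product: 3 8-phenylmenthyl acetoacetate
Conditions: xylene, 140 °C
Reagents that add atoms: none
Why: Thermolysis of the dioxinone releases acetylketene, which acylates the hindered secondary alcohol (acetoacetylation) without touching a stereocentre.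

Step 2
Reactants: 4 4-(tert-butyldimethylsilyloxy)but-2-yn-1-ol
Product: 5 4-bromo-1-(tert-butyldimethylsilyloxy)but-2-yne
Conditions: CBr4, PPh3, CH2Cl2, 0 °C
Reagents that add atoms: carbon tetrabromide, BrC(Br)(Br)Br
Why: Appel bromination of a primary propargylic alcohol is an SN2 displacement of the oxyphosphonium group and leaves the silyl ether intact.

Step 3
Reactants: 3 8-phenylmenthyl acetoacetate; 5 4-bromo-1-(tert-butyldimethylsilyloxy)but-2-yne
Product: 6 8-phenylmenthyl 8-(tert-butyldimethylsilyloxy)-3-oxooct-6-ynoate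
Conditions: NaH, THF, 0 °C; n-BuLi, 0 °C; then 5, 0 to 25 °C; H2O
Reagents that add atoms: none
Why: γ-Alkylation of the acetoacetate dianion, whose terminal carbanion is the more basic site and displaces the propargylic bromide by SN2 substitution.

Step 4
Reactants: 6 8-phenylmenthyl 8-(tert-butyldimethylsilyloxy)-3-oxooct-6-ynoate; 7 4-(tert-butyldimethylsilyloxy)butanal
Product: 9 8-phenylmenthyl 5-[(E)-1-iodo-2-(tert-butyldimethylsilyloxy)ethylidene]-2-oxo-6-[3-(tert-butyldimethylsilyloxy)propyl]cyclohexane-1-carboxylate, via alkylidene keto ester 8 (not isolated)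
Conditions: piperidinium acetate (10 mol%), 4 Å molecular sieves, CH2Cl2, 0 °C; then ZnI2 (2 equiv), 0 to 25 °C
Reagents that add atoms: zinc iodide, I[Zn]I
Why: Proposed new method: Knoevenagel condensation should give alkylidene acetoacetate 8, whose E and Z forms interconvert by reversible iodide conjugate addition once ZnI2 chelates the ketone and ester carbonyls, and only the isomer with the chain cis to the ester can fold the ketone-borne tether over the alkylidene, so the mixture is funnelled into one product. The alkyne carbon C-7 then attacks the electrophilic alkylidene carbon C-6 while iodide adds to the distal alkyne carbon from the opposite side (anti carbo-iodination), which closes the cyclohexane by a 6-endo-trig attack at the alkylidene that is exo-dig at the alkyne, and the zinc enolate is protonated on work-up. The closest known reaction types are the domino Knoevenagel/ene cyclization of alkylidene 1,3-dicarbonyl compounds under ZnBr2 and the zinc-halide-promoted halo-carbocyclization of alkyne-tethered alkylidene 1,3-dicarbonyl esters, extended here to an endo closure through the ketone side chain. The new stereocentre C-6 is controlled by the 8-phenylmenthyl ester, whose phenyl ring stacks over one face of the chelated alkylidene so that the tether adds to the open face. The step needs C–C closure to win over O-closure to a 4H-pyran and over Conia-ene attack by the enolate carbon, which chelation of both carbonyl oxygens to zinc and the concerted iodide delivery should secure. The anti addition places iodine cis to C-8, so the silyloxymethyl group (the later aldehyde) is cis to C-6 as the target requires.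

Step 5
Reactants: 9 8-phenylmenthyl 5-[(E)-1-iodo-2-(tert-butyldimethylsilyloxy)ethylidene]-2-oxo-6-[3-(tert-butyldimethylsilyloxy)propyl]cyclohexane-1-carboxylate
Product: 10 methyl 5-[(E)-1-iodo-2-(tert-butyldimethylsilyloxy)ethylidene]-2-oxo-6-[3-(tert-butyldimethylsilyloxy)propyl]cyclohexane-1-carboxylate
Conditions: MeOH, DMAP (0.3 equiv), toluene, 100 °C (sealed)
Reagents that add atoms: methanol, CO
Why: Transesterification of an enolizable β-keto ester runs through the acylketene (loss of the auxiliary alcohol from the enol), which methanol traps, and C-6 is not involved.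

Step 6
Reactants: 10 methyl 5-[(E)-1-iodo-2-(tert-butyldimethylsilyloxy)ethylidene]-2-oxo-6-[3-(tert-butyldimethylsilyloxy)propyl]cyclohexane-1-carboxylate; 11 methyl 4-iodobutanoate
Product: 12 methyl 5-[(E)-1-iodo-2-(tert-butyldimethylsilyloxy)ethylidene]-1-(4-methoxy-4-oxobutyl)-2-oxo-6-[3-(tert-butyldimethylsilyloxy)propyl]cyclohexane-1-carboxylate
Conditions: Cs2CO3, DMF, 25 °C
Reagents that add atoms: none
Why: C-alkylation of the cyclic β-keto ester enolate with a primary iodide; the electrophile should enter anti to the C-6 chain, which is pseudoaxial because of A(1,3) strain with the ester and the alkylidene, so the ester ends cis to that chain at the new quaternary centre C-11.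

Step 7
Reactants: 12 methyl 5-[(E)-1-iodo-2-(tert-butyldimethylsilyloxy)ethylidene]-1-(4-methoxy-4-oxobutyl)-2-oxo-6-[3-(tert-butyldimethylsilyloxy)propyl]cyclohexane-1-carboxylate
Product: 13 methyl 1-(4-methoxy-4-oxobutyl)-2-oxo-5-[(Z)-1-(tert-butyldimethylsilyloxy)propan-2-ylidene]-6-[3-(tert-butyldimethylsilyloxy)propyl]cyclohexane-1-carboxylate
Conditions: Me2Zn, Pd[P(t-Bu)3]2 (5 mol%), THF, 40 °C
Reagents that add atoms: dimethylzinc, C[Zn]C
Why: Negishi methylation of the alkenyl iodide proceeds with retention of the double-bond geometry and tolerates the ketone and the esters.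

Step 8
Reactants: 13 methyl 1-(4-methoxy-4-oxobutyl)-2-oxo-5-[(Z)-1-(tert-butyldimethylsilyloxy)propan-2-ylidene]-6-[3-(tert-butyldimethylsilyloxy)propyl]cyclohexane-1-carboxylate
Product: 14 methyl 2-hydroxy-1-(4-methoxy-4-oxobutyl)-2-methyl-5-[(Z)-1-(tert-butyldimethylsilyloxy)propan-2-ylidene]-6-[3-(tert-butyldimethylsilyloxy)propyl]cyclohexane-1-carboxylate
Conditions: MeMgBr, CeCl3, THF, −78 °C
Reagents that add atoms: methylmagnesium bromide, C[Mg]Br
Why: The organocerium reagent adds to the ketone only and should attack equatorially, because axial attack is blocked by the axial C-6 chain, which gives the axial tertiary alcohol at C-10 cis to that chain.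

Step 9
Reactants: 14 methyl 2-hydroxy-1-(4-methoxy-4-oxobutyl)-2-methyl-5-[(Z)-1-(tert-butyldimethylsilyloxy)propan-2-ylidene]-6-[3-(tert-butyldimethylsilyloxy)propyl]cyclohexane-1-carboxylate
Product: 15 methyl 6-hydroxy-6-methyl-1-oxo-9-[(Z)-1-(tert-butyldimethylsilyloxy)propan-2-ylidene]-10-[3-(tert-butyldimethylsilyloxy)propyl]spiro[4.5]decane-2-carboxylate
Conditions: LiN(SiMe3)2 (3 equiv), THF, −78 to 0 °C; AcOH
Reagents that add atoms: none
Why: Dieckmann condensation of the butanoate enolate onto the ester at the quaternary carbon closes the cyclopentanone (5-exo-trig) and is driven by deprotonation of the β-keto ester formed.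

Step 10
Reactants: 15 methyl 6-hydroxy-6-methyl-1-oxo-9-[(Z)-1-(tert-butyldimethylsilyloxy)propan-2-ylidene]-10-[3-(tert-butyldimethylsilyloxy)propyl]spiro[4.5]decane-2-carboxylate
Product: 16 methyl 1,6-dihydroxy-6-methyl-9-[(Z)-1-(tert-butyldimethylsilyloxy)propan-2-ylidene]-10-[3-(tert-butyldimethylsilyloxy)propyl]spiro[4.5]decane-2-carboxylate
Conditions: Me4NBH(OAc)3, MeCN/AcOH (1:1), −30 °C
Reagents that add atoms: none
Why: Evans–Saksena hydroxyl-directed reduction: the borohydride bound to the C-10 oxygen delivers hydride to the ketone face syn to C-10, giving the C-26 alcohol anti to it, and the enolizing β-keto ester should be reduced as the epimer with the ester opposite to the incoming hydride, giving the cis hydroxy ester at C-14.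

Step 11
Reactants: 16 methyl 1,6-dihydroxy-6-methyl-9-[(Z)-1-(tert-butyldimethylsilyloxy)propan-2-ylidene]-10-[3-(tert-butyldimethylsilyloxy)propyl]spiro[4.5]decane-2-carboxylate
Product: 17 methyl 6-methyl-1,6-bis(triethylsilyloxy)-9-[(Z)-1-(tert-butyldimethylsilyloxy)propan-2-ylidene]-10-[3-(tert-butyldimethylsilyloxy)propyl]spiro[4.5]decane-2-carboxylate
Conditions: Et3SiOTf, 2,6-lutidine, CH2Cl2, −40 to 0 °C
Reagents that add atoms: triethylsilyl trifluoromethanesulfonate, CC[Si](CC)(CC)OS(=O)(=O)C(F)(F)F
Why: Silyl triflate silylation caps the secondary and the hindered tertiary alcohol, so the later enolate steps cannot start a retro-aldol cleavage.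

Step 12
Reactants: 17 methyl 6-methyl-1,6-bis(triethylsilyloxy)-9-[(Z)-1-(tert-butyldimethylsilyloxy)propan-2-ylidene]-10-[3-(tert-butyldimethylsilyloxy)propyl]spiro[4.5]decane-2-carboxylate
Product: 19 1-{6-methyl-1,6-bis(triethylsilyloxy)-9-[(Z)-1-(tert-butyldimethylsilyloxy)propan-2-ylidene]-10-[3-(tert-butyldimethylsilyloxy)propyl]spiro[4.5]decan-2-yl}ethan-1-one, via silyl ketone 18 (not isolated)
Conditions: Me3SiCH2Li (3 equiv), THF/pentane, −78 to 0 °C; then MeOH, 0 °C
Reagents that add atoms: (trimethylsilyl)methyllithium, [Li]C[Si](C)(C)C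
Why: Ester-to-methyl-ketone conversion: the first adduct is deprotonated to its enolate, which stops a second addition, and methanolysis then removes the silyl group.

Step 13
Reactants: 19 1-{6-methyl-1,6-bis(triethylsilyloxy)-9-[(Z)-1-(tert-butyldimethylsilyloxy)propan-2-ylidene]-10-[3-(tert-butyldimethylsilyloxy)propyl]spiro[4.5]decan-2-yl}ethan-1-one
Product: 20 1-{6-methyl-1,6-bis(triethylsilyloxy)-9-[(Z)-1-(tert-butyldimethylsilyloxy)propan-2-ylidene]-10-[3-(tert-butyldimethylsilyloxy)propyl]spiro[4.5]decan-2-yl}ethenyl trifluoromethanesulfonate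
Conditions: KN(SiMe3)2, THF, −78 °C; then N-(5-chloropyridin-2-yl)triflimide, −78 °C
Reagents that add atoms: N-(5-chloropyridin-2-yl)-1,1,1-trifluoro-N-(trifluoromethylsulfonyl)methanesulfonamide, O=S(=O)(N(c1ccc(Cl)cn1)S(=O)(=O)C(F)(F)F)C(F)(F)F
Why: Kinetic deprotonation of the methyl ketone at the methyl group and O-sulfonylation give the terminal enol triflate without touching C-14.

Step 14
Reactants: 21 propargyl alcohol; 22 5-bromo-2-methylpent-2-ene
Product: 25 (2Z)-3-iodo-2-(4-methylpent-3-en-1-yl)prop-2-en-1-ol, via Grignard reagent 23 (not isolated), via alkenylmagnesium chelate 24 (not isolated)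
Conditions: 22, Mg, THF, 40 °C; then 21, CuI (10 mol%), Et2O, 0 to 35 °C; then I2, −50 to 0 °C
Reagents that add atoms: iodine, II
Why: Copper-catalysed anti-carbomagnesiation of the propargylic alkoxide puts the alkyl group on C-2 and magnesium, held in a five-membered chelate, on C-3 cis to the CH2O group, and iodinolysis with retention gives the Z iodide.

Step 15
Reactants: 25 (2Z)-3-iodo-2-(4-methylpent-3-en-1-yl)prop-2-en-1-ol; 26 (E)-1,2-bis(tributylstannyl)ethene
Product: 27 (2Z,4E)-2-(4-methylpent-3-en-1-yl)-5-(tributylstannyl)penta-2,4-dien-1-ol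
Conditions: 26 (2.5 equiv), PdCl2(MeCN)2 (5 mol%), DMF, 25 °C
Reagents that add atoms: none
Why: Stille coupling of the alkenyl iodide with an excess of the bis-stannane couples one tin terminus only, with retention at both double bonds.

Step 16
Reactants: 20 the enol triflate of step 13; 27 (2Z,4E)-2-(4-methylpent-3-en-1-yl)-5-(tributylstannyl)penta-2,4-dien-1-ol
Product: 28 (2Z,4E)-6-{6-methyl-1,6-bis(triethylsilyloxy)-9-[(Z)-1-(tert-butyldimethylsilyloxy)propan-2-ylidene]-10-[3-(tert-butyldimethylsilyloxy)propyl]spiro[4.5]decan-2-yl}-2-(4-methylpent-3-en-1-yl)hepta-2,4,6-trien-1-ol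
Conditions: Pd(PPh3)4 (10 mol%), CuCl, LiCl, DMSO, 60 °C
Reagents that add atoms: none
Why: Copper-accelerated Stille coupling joins the hindered enol triflate and the dienylstannane with retention of geometry and tolerates the free allylic alcohol.

Step 17
Reactants: 28 the triene alcohol of step 16
Product: 29 the acetate of 28 at C-28
Conditions: Ac2O, pyridine, DMAP (cat.), CH2Cl2, 0 °C
Reagents that add atoms: acetic anhydride, CC(=O)OC(C)=O
Why: Acylation of the only free hydroxyl group (primary, allylic).

Step 18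
Reactants: 29 the tetrasilylated triene acetate
Product: 30 (2Z,4E)-6-{1,6-dihydroxy-10-(3-hydroxypropyl)-9-[(Z)-1-hydroxypropan-2-ylidene]-6-methylspiro[4.5]decan-2-yl}-2-(4-methylpent-3-en-1-yl)hepta-2,4,6-trien-1-yl acetate
Conditions: HF·pyridine, pyridine, THF, 0 to 25 °C
Reagents that add atoms: none
Why: Buffered fluoride desilylation removes all four silyl ethers while the acetate and the triene should survive.

Step 19
Reactants: 30 the tetraol acetate of step 18
Product: 31 CNP0205332.1
Conditions: MnO2, CH2Cl2, 25 °C, dark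
Reagents that add atoms: none
Why: MnO2 oxidizes only the allylic primary alcohol to the enal; the saturated primary, the homoallylic secondary and the tertiary alcohols are inert and the Z geometry is kept.

**Compound list**

1 | 8-phenylmenthol, 5-methyl-2-(2-phenylpropan-2-yl)cyclohexan-1-ol; one enantiomer, configuration of the auxiliary not encoded in the SMILES of 1, 3, 6, 8, 9 and F1 | CC1CCC(C(C1)O)C(C)(C)c1ccccc1 | starting material
2 | 2,2,6-trimethyl-4H-1,3-dioxin-4-one | CC1=CC(=O)OC(C)(C)O1 | starting material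
3 | 8-phenylmenthyl acetoacetate (3-oxobutanoate of 1) | CC1CCC(C(C1)OC(=O)CC(C)=O)C(C)(C)c1ccccc1 | intermediate
4 | 4-(tert-butyldimethylsilyloxy)but-2-yn-1-ol | OCC#CCO[Si](C)(C)C(C)(C)C | starting material
5 | 4-bromo-1-(tert-butyldimethylsilyloxy)but-2-yne | BrCC#CCO[Si](C)(C)C(C)(C)C | intermediate
6 | 8-phenylmenthyl 8-(tert-butyldimethylsilyloxy)-3-oxooct-6-ynoate | CC1CCC(C(C1)OC(=O)CC(=O)CCC#CCO[Si](C)(C)C(C)(C)C)C(C)(C)c1ccccc1 | intermediate
7 | 4-(tert-butyldimethylsilyloxy)butanal | O=CCCCO[Si](C)(C)C(C)(C)C | starting material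
8 | 8-phenylmenthyl 8-(tert-butyldimethylsilyloxy)-2-[4-(tert-butyldimethylsilyloxy)butylidene]-3-oxooct-6-ynoate, E/Z mixture at the alkylidene | CC1CCC(C(C1)OC(=O)C(=CCCCO[Si](C)(C)C(C)(C)C)C(=O)CCC#CCO[Si](C)(C)C(C)(C)C)C(C)(C)c1ccccc1 | intermediate (not isolated)
9 | 8-phenylmenthyl 5-[(E)-1-iodo-2-(tert-butyldimethylsilyloxy)ethylidene]-2-oxo-6-[3-(tert-butyldimethylsilyloxy)propyl]cyclohexane-1-carboxylate; ring C-6 (= C-6 of the target) configured as in the target, iodine cis to ring C-4, ring C-1 labile (keto–enol) | CC1CCC(C(C1)OC(=O)C2[C@H](CCCO[Si](C)(C)C(C)(C)C)/C(=C(/I)CO[Si](C)(C)C(C)(C)C)CCC2=O)C(C)(C)c1ccccc1 | intermediate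
10 | methyl 5-[(E)-1-iodo-2-(tert-butyldimethylsilyloxy)ethylidene]-2-oxo-6-[3-(tert-butyldimethylsilyloxy)propyl]cyclohexane-1-carboxylate; stereochemistry as in 9 | COC(=O)C1[C@H](CCCO[Si](C)(C)C(C)(C)C)/C(=C(/I)CO[Si](C)(C)C(C)(C)C)CCC1=O | intermediate
11 | methyl 4-iodobutanoate | COC(=O)CCCI | starting material
12 | methyl 5-[(E)-1-iodo-2-(tert-butyldimethylsilyloxy)ethylidene]-1-(4-methoxy-4-oxobutyl)-2-oxo-6-[3-(tert-butyldimethylsilyloxy)propyl]cyclohexane-1-carboxylate; ring ester cis to the C-6 chain, butanoate arm trans | COC(=O)CCC[C@]1([C@H](CCCO[Si](C)(C)C(C)(C)C)/C(=C(/I)CO[Si](C)(C)C(C)(C)C)CCC1=O)C(=O)OC | intermediate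
13 | methyl 1-(4-methoxy-4-oxobutyl)-2-oxo-5-[(Z)-1-(tert-butyldimethylsilyloxy)propan-2-ylidene]-6-[3-(tert-butyldimethylsilyloxy)propyl]cyclohexane-1-carboxylate; silyloxymethyl cis to ring C-6 | COC(=O)CCC[C@]1([C@H](CCCO[Si](C)(C)C(C)(C)C)/C(=C(/C)CO[Si](C)(C)C(C)(C)C)CCC1=O)C(=O)OC | intermediate
14 | methyl 2-hydroxy-1-(4-methoxy-4-oxobutyl)-2-methyl-5-[(Z)-1-(tert-butyldimethylsilyloxy)propan-2-ylidene]-6-[3-(tert-butyldimethylsilyloxy)propyl]cyclohexane-1-carboxylate; tertiary hydroxyl cis to the C-6 chain and to the ring ester | COC(=O)CCC[C@]1([C@H](CCCO[Si](C)(C)C(C)(C)C)/C(=C(/C)CO[Si](C)(C)C(C)(C)C)CC[C@]1(C)O)C(=O)OC | intermediate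
15 | methyl 6-hydroxy-6-methyl-1-oxo-9-[(Z)-1-(tert-butyldimethylsilyloxy)propan-2-ylidene]-10-[3-(tert-butyldimethylsilyloxy)propyl]spiro[4.5]decane-2-carboxylate; spiro C-5, C-6 and C-10 as in the target, C-2 labile | COC(=O)C1CC[C@]2([C@H](CCCO[Si](C)(C)C(C)(C)C)/C(=C(/C)CO[Si](C)(C)C(C)(C)C)CC[C@]2(C)O)C1=O | intermediate
16 | methyl 1,6-dihydroxy-6-methyl-9-[(Z)-1-(tert-butyldimethylsilyloxy)propan-2-ylidene]-10-[3-(tert-butyldimethylsilyloxy)propyl]spiro[4.5]decane-2-carboxylate; C-1 hydroxyl cis to the C-2 ester and to C-10, trans to C-6 on the cyclopentane | COC(=O)[C@@H]1CC[C@]2([C@H](CCCO[Si](C)(C)C(C)(C)C)/C(=C(/C)CO[Si](C)(C)C(C)(C)C)CC[C@]2(C)O)[C@@H]1O | intermediate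
17 | 1,6-bis(triethylsilyl) ether of 16 | COC(=O)[C@@H]1CC[C@]2([C@H](CCCO[Si](C)(C)C(C)(C)C)/C(=C(/C)CO[Si](C)(C)C(C)(C)C)CC[C@]2(C)O[Si](CC)(CC)CC)[C@@H]1O[Si](CC)(CC)CC | intermediate
18 | (trimethylsilyl)methyl ketone corresponding to ester 17 | C[Si](C)(C)CC(=O)[C@@H]1CC[C@]2([C@H](CCCO[Si](C)(C)C(C)(C)C)/C(=C(/C)CO[Si](C)(C)C(C)(C)C)CC[C@]2(C)O[Si](CC)(CC)CC)[C@@H]1O[Si](CC)(CC)CC | intermediate (not isolated)
19 | methyl ketone: 1-{6-methyl-1,6-bis(triethylsilyloxy)-9-[(Z)-1-(tert-butyldimethylsilyloxy)propan-2-ylidene]-10-[3-(tert-butyldimethylsilyloxy)propyl]spiro[4.5]decan-2-yl}ethan-1-one | CC(=O)[C@@H]1CC[C@]2([C@H](CCCO[Si](C)(C)C(C)(C)C)/C(=C(/C)CO[Si](C)(C)C(C)(C)C)CC[C@]2(C)O[Si](CC)(CC)CC)[C@@H]1O[Si](CC)(CC)CC | intermediate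
20 | terminal enol triflate of 19 | C=C(OS(=O)(=O)C(F)(F)F)[C@@H]1CC[C@]2([C@H](CCCO[Si](C)(C)C(C)(C)C)/C(=C(/C)CO[Si](C)(C)C(C)(C)C)CC[C@]2(C)O[Si](CC)(CC)CC)[C@@H]1O[Si](CC)(CC)CC | intermediate
21 | propargyl alcohol | C#CCO | starting material
22 | 5-bromo-2-methylpent-2-ene | CC(C)=CCCBr | starting material
23 | (4-methylpent-3-en-1-yl)magnesium bromide | CC(C)=CCC[Mg]Br | intermediate (not isolated)
24 | 4-(4-methylpent-3-en-1-yl)-2,5-dihydro-1,2-oxamagnesole (cyclic alkenylmagnesium alkoxide) | CC(C)=CCCC1=C[Mg]OC1 | intermediate (not isolated)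
25 | (2Z)-3-iodo-2-(4-methylpent-3-en-1-yl)prop-2-en-1-ol (iodine cis to CH2OH) | I/C=C(/CCC=C(C)C)CO | intermediate
26 | (E)-1,2-bis(tributylstannyl)ethene | CCCC[Sn](CCCC)(CCCC)/C=C/[Sn](CCCC)(CCCC)CCCC | starting material
27 | (2Z,4E)-2-(4-methylpent-3-en-1-yl)-5-(tributylstannyl)penta-2,4-dien-1-ol | CCCC[Sn](CCCC)(CCCC)/C=C/C=C(/CCC=C(C)C)CO | intermediate
28 | tetrasilylated triene alcohol (free C-28 hydroxyl) | C=C(/C=C/C=C(/CCC=C(C)C)CO)[C@@H]1CC[C@]2([C@H](CCCO[Si](C)(C)C(C)(C)C)/C(=C(/C)CO[Si](C)(C)C(C)(C)C)CC[C@]2(C)O[Si](CC)(CC)CC)[C@@H]1O[Si](CC)(CC)CC | intermediate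
29 | tetrasilylated triene acetate | C=C(/C=C/C=C(/CCC=C(C)C)COC(C)=O)[C@@H]1CC[C@]2([C@H](CCCO[Si](C)(C)C(C)(C)C)/C(=C(/C)CO[Si](C)(C)C(C)(C)C)CC[C@]2(C)O[Si](CC)(CC)CC)[C@@H]1O[Si](CC)(CC)CC | intermediate
30 | tetraol acetate (C-1 at the alcohol level) | C=C(/C=C/C=C(/CCC=C(C)C)COC(C)=O)[C@@H]1CC[C@]2([C@H](CCCO)/C(=C(/C)CO)CC[C@]2(C)O)[C@@H]1O | intermediate
31 | CNP0205332.1, (2Z,4E)-6-{(1R,2S,5S,6S,10R)-1,6-dihydroxy-10-(3-hydroxypropyl)-6-methyl-9-[(Z)-1-oxopropan-2-ylidene]spiro[4.5]decan-2-yl}-2-(4-methylpent-3-en-1-yl)hepta-2,4,6-trien-1-yl acetate; (6R,10S,11S,14S,26R) in the iridal numbering | C=C(/C=C/C=C(/CCC=C(C)C)COC(C)=O)[C@@H]1CC[C@]2([C@H](CCCO)/C(=C(/C)C=O)CC[C@]2(C)O)[C@@H]1O | target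

**Step count**

Total step count: 19. Longest linear sequence: 16 steps (steps 1, 3 to 13, 16 to 19).

**Steps most likely to fail**

Step 4 (bears the label). The alkyne carrying a propargylic ether may be too weak a nucleophile. Ring closure through oxygen (4H-pyran) or through the enolate carbon (Conia-ene) may compete, and the auxiliary may give poor facial selectivity. Fallback with known chemistry, setting out from 6 (of the enantiomeric series that gives the target configuration at C-6 in F1) and 7 and returning at 9: the Knoevenagel condensation is run alone (piperidinium acetate, CH2Cl2, sieves) and 8 is isolated as the E/Z mixture. Then 8 is treated with Bu3SnH and Et3B/air in the presence of MgBr2·OEt2 at −78 °C. The stannyl radical adds reversibly to the alkyne, and only the vinyl radical at C-7 can close (6-endo) onto the chelated, auxiliary-shielded alkylidene, which funnels the mixture. The bulky stannyl group should end up trans to the new bond, giving 8-phenylmenthyl 2-oxo-6-[3-(tert-butyldimethylsilyloxy)propyl]-5-[(E)-2-(tert-butyldimethylsilyloxy)-1-(tributylstannyl)ethylidene]cyclohexane-1-carboxylate F1. Iododestannylation (I2, CH2Cl2, 0 °C) with retention would then give 9.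

Step 9. Retro-aldol opening of the cyclohexane from the tertiary alkoxide may compete with the Claisen closure onto the hindered ester. Fallback setting out from 14 and returning at 15: the tertiary alcohol is first capped (Me3SiOTf, 2,6-lutidine) to give the trimethylsilyl ether of 14 F2. The Dieckmann condensation is then run on the ether with LiN(SiMe3)2 to give the trimethylsilyl ether of 15 F3. Citric acid in methanol removes the silyl group and gives 15.

Step 10. Hydride delivery from the hindered tertiary alkoxyborohydride may be slow, so undirected reduction from the wrong face or incomplete funnelling of the C-14 epimers may occur. Fallback setting out from 15 and returning at 16: a ketoreductase (chosen from an enzyme panel, with cofactor recycling) carries out a dynamic kinetic reduction of the racemizing β-keto ester. This is the known biocatalytic route to cis-2-hydroxycycloalkanecarboxylates, with the configuration at C-26 set by the enzyme and not by the substrate.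

Further compounds
F1 | step 4 | 8-phenylmenthyl 2-oxo-6-[3-(tert-butyldimethylsilyloxy)propyl]-5-[(E)-2-(tert-butyldimethylsilyloxy)-1-(tributylstannyl)ethylidene]cyclohexane-1-carboxylate | CC1CCC(C(C1)OC(=O)C2[C@H](CCCO[Si](C)(C)C(C)(C)C)/C(=C(/[Sn](CCCC)(CCCC)CCCC)CO[Si](C)(C)C(C)(C)C)CCC2=O)C(C)(C)c1ccccc1
F2 | step 9 | trimethylsilyl ether of 14 | COC(=O)CCC[C@]1([C@H](CCCO[Si](C)(C)C(C)(C)C)/C(=C(/C)CO[Si](C)(C)C(C)(C)C)CC[C@]1(C)O[Si](C)(C)C)C(=O)OC
F3 | step 9 | trimethylsilyl ether of 15 | COC(=O)C1CC[C@]2([C@H](CCCO[Si](C)(C)C(C)(C)C)/C(=C(/C)CO[Si](C)(C)C(C)(C)C)CC[C@]2(C)O[Si](C)(C)C)C1=O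
F0 | step 10 | none | none
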